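Numbering follows eremophilane: ring A is C1–C2–C3–C4–C5–C10 and ring B is C5–C6–C7–C8–C9–C10. The retrosynthesis cuts C9–O, C7=C11 and the ester C–O at C3, then C3–C4 (ring A), and last C5–C6 and C9–C10 (ring B).
Feature behind the key cut: in ring A the carbinol C3 and the methyl-bearing C4 are neighbouring trans-diequatorial stereocentres next to quaternary C5. This O–C3–C4–C array is what a C3 ketyl leaves when it adds to an alkene attached to C5. A sulfone on that alkene activates it and is later exchanged for H to give the C4 methyl.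
Forward order: ring B forms first by a Diels–Alder reaction and ring A second by the SmI2 closure. The trienoic acid (two olefinations from nonenone) is then esterified at C3, the isopropylidene group is built at C7 from the silyl enol ether left there by the cycloaddition (until then the mask of C8), and C9 is hydroxylated last.
Stereochemistry: C5 and C10 come from the catalyst (absolute) and from the E geometry of the dienophile (relative). C3 and C4 come from a chair transition state on the ring-B template. C9 comes from attack anti to the axial C5 methyl, which also gives the more stable equatorial epimer. The triene geometry comes from E-selective olefinations.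
Key step: step 6

Assumption: the facial sense of the cycloaddition in step 3 is taken from the formyl C–H···O binding model for N-protonated oxazaborolidines, in which the (R)-catalyst covers the Re face of the formyl-bearing alkene carbon. Both antipodes of the catalyst are commercial, so a reversed sense would only mean using the other one.

Step 1
Reactants: 1 methyl vinyl ketone
Product: 2 diene 2-(triisopropylsilyloxy)buta-1,3-diene
Conditions: i-Pr3SiOTf, Et3N, Et2O, 0 °C → rt
Reagents that add atoms: triisopropylsilyl triflate, CC(C)[Si](OS(=O)(=O)C(F)(F)F)(C(C)C)C(C)C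
Why: Soft enolisation with a silyl triflate and an amine (silyl enol ether formation) can only take a proton from the methyl group and so gives the 2-silyloxydiene; no stereocentre is formed.

Step 2
Reactants: 3 methyl 4-oxobutanoate
Product: 4 enal methyl (E)-5-methyl-6-oxohex-4-enoate
Conditions: Ph3P=C(CH3)CHO, toluene, 80 °C
Reagents that add atoms: 2-(triphenylphosphoranylidene)propanal, CC(C=O)=P(c1ccccc1)(c1ccccc1)c1ccccc1
Why: Wittig olefination with a stabilised α-branched ylide is reliably E-selective and stops after one homologation, because the product enal is far less electrophilic than the aliphatic aldehyde.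

Step 3
Reactants: 2 diene 2-(triisopropylsilyloxy)buta-1,3-diene; 4 enal methyl (E)-5-methyl-6-oxohex-4-enoate
Product: 5 methyl 3-[(1S,6S)-6-formyl-6-methyl-3-(triisopropylsilyloxy)cyclohex-3-en-1-yl]propanoate
Conditions: 2 (1.5 equiv), (R)-3,3-diphenyl-1-(o-tolyl)tetrahydro-1H,3H-pyrrolo[1,2-c][1,3,2]oxazaborole (20 mol %), Tf2NH (18 mol %), CH2Cl2, −78 → −40 °C
Reagents that add atoms: none
Why: In this enantioselective Diels–Alder reaction under cationic oxazaborolidine catalysis, known both for 2-silyloxydienes and for 2-methyl-2-enals, the silyloxy group directs the para orientation (C9 to C10, C6 to C5), suprafacial addition turns the E geometry of 4 into the cis relation of C5 methyl and C10 chain (formyl trans to the chain), and the catalyst leaves only the Si face of C5 open, so both centres should form as S.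

Step 4
Reactants: 5 methyl 3-[(1S,6S)-6-formyl-6-methyl-3-(triisopropylsilyloxy)cyclohex-3-en-1-yl]propanoate
Product: 6 methyl 3-[(1S,6S)-6-methyl-6-[(E)-2-(phenylsulfonyl)ethenyl]-3-(triisopropylsilyloxy)cyclohex-3-en-1-yl]propanoate
Conditions: (EtO)2P(O)CH2SO2Ph, NaH, THF, 0 °C → rt
Reagents that add atoms: diethyl (phenylsulfonylmethyl)phosphonate, CCOP(=O)(CS(=O)(=O)c1ccccc1)OCC
Why: Horner–Wadsworth–Emmons olefination with a sulfonyl-stabilised phosphonate anion converts hindered non-enolisable aldehydes into (E)-vinyl sulfones, and the weakly basic anion leaves the methyl ester and the silyl enol ether untouched.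

Step 5
Reactants: 6 methyl 3-[(1S,6S)-6-methyl-6-[(E)-2-(phenylsulfonyl)ethenyl]-3-(triisopropylsilyloxy)cyclohex-3-en-1-yl]propanoate
Product: 7 3-[(1S,6S)-6-methyl-6-[(E)-2-(phenylsulfonyl)ethenyl]-3-(triisopropylsilyloxy)cyclohex-3-en-1-yl]propanal
Conditions: i-Bu2AlH (1.1 equiv), CH2Cl2, −78 °C
Reagents that add atoms: none
Why: Partial reduction of a methyl ester with one equivalent of i-Bu2AlH at −78 °C stops at the aldehyde level, and the vinyl sulfone and silyl enol ether are inert to the reagent at this temperature.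

Step 6
Reactants: 7 3-[(1S,6S)-6-methyl-6-[(E)-2-(phenylsulfonyl)ethenyl]-3-(triisopropylsilyloxy)cyclohex-3-en-1-yl]propanal
Product: 11 (1R,2R,4aS,8aS)-8a-methyl-1-(phenylsulfonylmethyl)-6-(triisopropylsilyloxy)-1,2,3,4,4a,5,8,8a-octahydronaphthalen-2-ol, via samarium ketyl 8 (not isolated), via cyclised α-sulfonyl radical 9 (not isolated), via α-sulfonyl organosamarium 10 (not isolated)
Conditions: SmI2 (3 equiv, 0.1 M in THF), MeOH (4 equiv), THF (0.01 M in 7), −78 → 0 °C
Reagents that add atoms: samarium diiodide, I[Sm]I (its atoms stand in 8, 9 and 10 only; the product takes up hydrogen alone)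
Why: SmI2 gives one electron to the formyl group; the ketyl 8, bound to trivalent samarium, attacks C4 (the β-carbon of the vinyl sulfone) through C3, the α-sulfonyl radical 9 takes a second electron, and MeOH protonates the carbanion and the alkoxide of 10. The closest known reaction type is the SmI2 ketyl–olefin cyclisation of aldehydes onto enoates and vinyl sulfones, which delivers trans-2-substituted cycloalkanols. Ring A closes in the 6-exo-trig mode, and only the ring-B half-chair with the C10 chain and the C5 alkenyl group equatorial and the C5 methyl axial lets C3 reach C4, so the decalin is trans-fused. C4 is controlled by the chair-like transition state, in which the alkene terminus lies equatorial to avoid the axial hydrogens on C2 and C10, so that CH2SO2Ph ends on the β face, cis to the C5 methyl. C3 is controlled in the same chair by the bulky samarium-bound oxygen, which takes the equatorial site where it can also bridge to a sulfonyl oxygen, giving the 3α-hydroxyl trans to the C4 branch. The selectivity needed is reduction of the aldehyde alone and cyclisation ahead of further reduction: the C8 carbonyl is hidden as an enol ether that SmI2 does not reduce, the sulfone lowers the alkene LUMO for the nucleophilic ketyl, leaving out HMPA keeps the C–S bond intact, and high dilution disfavours pinacol coupling.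

Step 7
Reactants: 11 (1R,2R,4aS,8aS)-8a-methyl-1-(phenylsulfonylmethyl)-6-(triisopropylsilyloxy)-1,2,3,4,4a,5,8,8a-octahydronaphthalen-2-ol
Product: 12 (1R,2R,4aS,8aS)-1,8a-dimethyl-6-(triisopropylsilyloxy)-1,2,3,4,4a,5,8,8a-octahydronaphthalen-2-ol
Conditions: 6% Na(Hg), Na2HPO4, MeOH–THF, −20 → 0 °C
Reagents that add atoms: none
Why: Reductive desulfonylation of an alkyl aryl sulfone with buffered sodium amalgam replaces C–S by C–H without touching a stereocentre; the hydroxyl sits γ to sulfur, so no Julia-type elimination is possible, and the buffer spares the silyl enol ether.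

Step 8
Reactants: 13 (E)-non-3-en-2-one
Product: 14 ethyl (2E,4E)-3-methyldeca-2,4-dienoate
Conditions: (EtO)2P(O)CH2CO2Et, NaH, THF, 0 °C → rt
Reagents that add atoms: triethyl phosphonoacetate, CCOC(=O)CP(=O)(OCC)OCC
Why: Horner–Wadsworth–Emmons olefination of a methyl alkenyl ketone places the ester trans to the larger alkenyl group, so the new trisubstituted alkene should be mainly E, and the minor Z isomer can be removed by chromatography.

Step 9
Reactants: 14 ethyl (2E,4E)-3-methyldeca-2,4-dienoate
Product: 15 (2E,4E)-3-methyldeca-2,4-dien-1-ol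
Conditions: i-Bu2AlH (2.2 equiv), CH2Cl2, −78 °C
Reagents that add atoms: none
Why: 1,2-Reduction of a conjugated ester with excess i-Bu2AlH gives the allylic alcohol without disturbing the diene geometry.

Step 10
Reactants: 15 (2E,4E)-3-methyldeca-2,4-dien-1-ol
Product: 16 (2E,4E)-3-methyldeca-2,4-dienal
Conditions: MnO2, CH2Cl2, rt
Reagents that add atoms: none
Why: MnO2 oxidation is selective for allylic alcohols and stops at the enal with the alkene geometry retained.

Step 11
Reactants: 16 (2E,4E)-3-methyldeca-2,4-dienal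
Product: 17 ethyl (2E,4E,6E)-5-methyldodeca-2,4,6-trienoate
Conditions: (EtO)2P(O)CH2CO2Et, NaH, THF, 0 °C
Reagents that add atoms: triethyl phosphonoacetate, CCOC(=O)CP(=O)(OCC)OCC
Why: Horner–Wadsworth–Emmons olefination of an enal with phosphonoacetate anion is strongly E-selective and completes the all-E triene.

Step 12
Reactants: 17 ethyl (2E,4E,6E)-5-methyldodeca-2,4,6-trienoate
Product: 18 (2E,4E,6E)-5-methyldodeca-2,4,6-trienoic acid
Conditions: LiOH, THF–EtOH–H2O, rt; then 1 M HCl
Reagents that add atoms: lithium hydroxide, [Li+].[OH-] (its oxygen ends in the carboxyl group)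
Why: Saponification of the ethyl ester by acyl–oxygen cleavage at room temperature leaves the triene untouched.

Step 13
Reactants: 18 (2E,4E,6E)-5-methyldodeca-2,4,6-trienoic acid; 12 (1R,2R,4aS,8aS)-1,8a-dimethyl-6-(triisopropylsilyloxy)-1,2,3,4,4a,5,8,8a-octahydronaphthalen-2-ol
Product: 20 (1R,2R,4aS,8aS)-1,8a-dimethyl-6-(triisopropylsilyloxy)-1,2,3,4,4a,5,8,8a-octahydronaphthalen-2-yl (2E,4E,6E)-5-methyldodeca-2,4,6-trienoate, via mixed anhydride 19 (not isolated)
Conditions: 2,4,6-Cl3C6H2COCl, Et3N, toluene, rt; then 12, 4-(dimethylamino)pyridine, toluene, rt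
Reagents that add atoms: 2,4,6-trichlorobenzoyl chloride, O=C(Cl)c1c(Cl)cc(Cl)cc1Cl (its aroyl group stands in 19 only)
Why: In the Yamaguchi esterification 4-(dimethylamino)pyridine attacks the less hindered trienoyl carbonyl of 19 and passes the acyl group to the equatorial C3 hydroxyl with retention at C3, under conditions mild enough for the silyl enol ether.

Step 14
Reactants: 20 (1R,2R,4aS,8aS)-1,8a-dimethyl-6-(triisopropylsilyloxy)-1,2,3,4,4a,5,8,8a-octahydronaphthalen-2-yl (2E,4E,6E)-5-methyldodeca-2,4,6-trienoate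
Product: 21 (1R,2R,4aS,7S,8aS)-7-(2-hydroxypropan-2-yl)-1,8a-dimethyl-6-oxodecahydronaphthalen-2-yl (2E,4E,6E)-5-methyldodeca-2,4,6-trienoate
Conditions: acetone (5 equiv), TiCl4 (1.5 equiv), CH2Cl2, −78 °C
Reagents that add atoms: acetone, CC(C)=O
Why: In this Mukaiyama aldol addition the enol ether fixed at C7=C8 by the cycloaddition attacks TiCl4-activated acetone through C7 only, so no choice between C7 and C9 arises; attack from the α face, away from the axial C5 methyl, should give the equatorial 7α isomer, a centre that is erased in the next step.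

Step 15
Reactants: 21 (1R,2R,4aS,7S,8aS)-7-(2-hydroxypropan-2-yl)-1,8a-dimethyl-6-oxodecahydronaphthalen-2-yl (2E,4E,6E)-5-methyldodeca-2,4,6-trienoate
Product: 23 (1R,2R,4aS,8aS)-1,8a-dimethyl-6-oxo-7-(propan-2-ylidene)decahydronaphthalen-2-yl (2E,4E,6E)-5-methyldodeca-2,4,6-trienoate, via tertiary mesylate 22 (not isolated)
Conditions: MsCl, Et3N, CH2Cl2, 0 °C; then DBU, rt
Reagents that add atoms: methanesulfonyl chloride, CS(=O)(=O)Cl (its sulfonyl group stands in 22 only)
Why: Mesylation of the tertiary aldol hydroxyl followed by base-induced E1cB elimination through the acidic C7–H is a standard aldol dehydration and gives the conjugated tetrasubstituted isopropylidene ketone.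

Step 16
Reactants: 23 (1R,2R,4aS,8aS)-1,8a-dimethyl-6-oxo-7-(propan-2-ylidene)decahydronaphthalen-2-yl (2E,4E,6E)-5-methyldodeca-2,4,6-trienoate
Product: 25 (1R,2R,4aR,5S,8aR)-5-hydroxy-1,8a-dimethyl-6-oxo-7-(propan-2-ylidene)decahydronaphthalen-2-yl (2E,4E,6E)-5-methyldodeca-2,4,6-trienoate, via sodium enolate 24 (not isolated)
Conditions: NaN(SiMe3)2 (1.1 equiv), THF, −78 °C; then 2-(phenylsulfonyl)-3-phenyloxaziridine, −78 °C; AcOH
Reagents that add atoms: 2-(phenylsulfonyl)-3-phenyloxaziridine, O=S(=O)(N1OC1c1ccccc1)c1ccccc1; sodium bis(trimethylsilyl)amide, [Na+].C[Si](C)(C)[N-][Si](C)(C)C (its sodium stands in 24 only)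
Why: In this Davis oxidation of a kinetic cross-conjugated enolate, the hindered amide should take the α′ proton at C9 (C7 has none left and the trienoate has no α-hydrogen) and the N-sulfonyloxaziridine should deliver oxygen to the α face of C9, opposite the axial C5 methyl, giving the equatorial 9α-alcohol, which is also the more stable epimer.

Compound list
1 | methyl vinyl ketone | CC(=O)C=C | starting material
2 | 2-(triisopropylsilyloxy)buta-1,3-diene | C=CC(=C)O[Si](C(C)C)(C(C)C)C(C)C | intermediate
3 | methyl 4-oxobutanoate | COC(=O)CCC=O | starting material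
4 | methyl (E)-5-methyl-6-oxohex-4-enoate | COC(=O)CC/C=C(\C)C=O | intermediate
5 | methyl 3-[(1S,6S)-6-formyl-6-methyl-3-(triisopropylsilyloxy)cyclohex-3-en-1-yl]propanoate (ring B; C10 chain cis to C5 methyl) | COC(=O)CC[C@H]1CC(O[Si](C(C)C)(C(C)C)C(C)C)=CC[C@]1(C)C=O | intermediate
6 | methyl 3-[(1S,6S)-6-methyl-6-[(E)-2-(phenylsulfonyl)ethenyl]-3-(triisopropylsilyloxy)cyclohex-3-en-1-yl]propanoate | COC(=O)CC[C@H]1CC(O[Si](C(C)C)(C(C)C)C(C)C)=CC[C@]1(C)/C=C/S(=O)(=O)c1ccccc1 | intermediate
7 | 3-[(1S,6S)-6-methyl-6-[(E)-2-(phenylsulfonyl)ethenyl]-3-(triisopropylsilyloxy)cyclohex-3-en-1-yl]propanal (precursor of the key step) | O=CCC[C@H]1CC(O[Si](C(C)C)(C(C)C)C(C)C)=CC[C@]1(C)/C=C/S(=O)(=O)c1ccccc1 | intermediate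
8 | samarium ketyl of 7 (C3 radical, oxygen bound to diiodosamarium) | I[Sm](I)O[CH]CC[C@H]1CC(O[Si](C(C)C)(C(C)C)C(C)C)=CC[C@]1(C)/C=C/S(=O)(=O)c1ccccc1 | intermediate
9 | cyclised α-sulfonyl radical (C3–C4 bond formed, 3α-alkoxide on diiodosamarium) | I[Sm](I)O[C@@H]1CC[C@H]2CC(O[Si](C(C)C)(C(C)C)C(C)C)=CC[C@]2(C)[C@H]1[CH]S(=O)(=O)c1ccccc1 | intermediate
10 | α-sulfonyl organosamarium (carbanion carbon and 3α-oxygen each on diiodosamarium) | I[Sm](I)O[C@@H]1CC[C@H]2CC(O[Si](C(C)C)(C(C)C)C(C)C)=CC[C@]2(C)[C@H]1C([Sm](I)I)S(=O)(=O)c1ccccc1 | intermediate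
11 | (1R,2R,4aS,8aS)-8a-methyl-1-(phenylsulfonylmethyl)-6-(triisopropylsilyloxy)-1,2,3,4,4a,5,8,8a-octahydronaphthalen-2-ol (trans-decalin; 3α-OH, 4β-CH2SO2Ph, 5β-Me, 10α-H) | O[C@@H]1CC[C@H]2CC(O[Si](C(C)C)(C(C)C)C(C)C)=CC[C@]2(C)[C@H]1CS(=O)(=O)c1ccccc1 | intermediate
12 | (1R,2R,4aS,8aS)-1,8a-dimethyl-6-(triisopropylsilyloxy)-1,2,3,4,4a,5,8,8a-octahydronaphthalen-2-ol | O[C@@H]1CC[C@H]2CC(O[Si](C(C)C)(C(C)C)C(C)C)=CC[C@]2(C)[C@H]1C | intermediate
13 | (E)-non-3-en-2-one | CCCCC/C=C/C(C)=O | starting material
14 | ethyl (2E,4E)-3-methyldeca-2,4-dienoate | CCCCC/C=C/C(C)=C/C(=O)OCC | intermediate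
15 | (2E,4E)-3-methyldeca-2,4-dien-1-ol | CCCCC/C=C/C(C)=C/CO | intermediate
16 | (2E,4E)-3-methyldeca-2,4-dienal | CCCCC/C=C/C(C)=C/C=O | intermediate
17 | ethyl (2E,4E,6E)-5-methyldodeca-2,4,6-trienoate | CCCCC/C=C/C(C)=C/C=C/C(=O)OCC | intermediate
18 | (2E,4E,6E)-5-methyldodeca-2,4,6-trienoic acid | CCCCC/C=C/C(C)=C/C=C/C(=O)O | intermediate
19 | (2E,4E,6E)-5-methyldodeca-2,4,6-trienoic 2,4,6-trichlorobenzoic anhydride | CCCCC/C=C/C(C)=C/C=C/C(=O)OC(=O)c1c(Cl)cc(Cl)cc1Cl | intermediate
20 | (1R,2R,4aS,8aS)-1,8a-dimethyl-6-(triisopropylsilyloxy)-1,2,3,4,4a,5,8,8a-octahydronaphthalen-2-yl (2E,4E,6E)-5-methyldodeca-2,4,6-trienoate | CCCCC/C=C/C(C)=C/C=C/C(=O)O[C@@H]1CC[C@H]2CC(O[Si](C(C)C)(C(C)C)C(C)C)=CC[C@]2(C)[C@H]1C | intermediate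
21 | (1R,2R,4aS,7S,8aS)-7-(2-hydroxypropan-2-yl)-1,8a-dimethyl-6-oxodecahydronaphthalen-2-yl (2E,4E,6E)-5-methyldodeca-2,4,6-trienoate | CCCCC/C=C/C(C)=C/C=C/C(=O)O[C@@H]1CC[C@H]2CC(=O)[C@H](C(C)(C)O)C[C@]2(C)[C@H]1C | intermediate
22 | tertiary methanesulfonate of 21 | CCCCC/C=C/C(C)=C/C=C/C(=O)O[C@@H]1CC[C@H]2CC(=O)[C@H](C(C)(C)OS(C)(=O)=O)C[C@]2(C)[C@H]1C | intermediate
23 | (1R,2R,4aS,8aS)-1,8a-dimethyl-6-oxo-7-(propan-2-ylidene)decahydronaphthalen-2-yl (2E,4E,6E)-5-methyldodeca-2,4,6-trienoate | CCCCC/C=C/C(C)=C/C=C/C(=O)O[C@@H]1CC[C@H]2CC(=O)C(=C(C)C)C[C@]2(C)[C@H]1C | intermediate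
24 | sodium C8=C9 enolate of 23 | [Na+].CCCCC/C=C/C(C)=C/C=C/C(=O)O[C@@H]1CC[C@H]2C=C([O-])C(=C(C)C)C[C@]2(C)[C@H]1C | intermediate
25 | (1R,2R,4aR,5S,8aR)-5-hydroxy-1,8a-dimethyl-6-oxo-7-(propan-2-ylidene)decahydronaphthalen-2-yl (2E,4E,6E)-5-methyldodeca-2,4,6-trienoate (CNP0211657.1; 3α-acyloxy, 4β-Me, 5β-Me, 9α-OH, 10α-H) | CCCCC/C=C/C(C)=C/C=C/C(=O)O[C@@H]1CC[C@H]2[C@H](O)C(=O)C(=C(C)C)C[C@]2(C)[C@H]1C | target

Total step count: 16.
Longest linear sequence: 10 steps (step 1 or 2, then steps 3–7 and 13–16). The acid branch (steps 8–12) joins at step 13.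

Steps most likely to fail

Step 3. The trisubstituted enal may add too slowly. The silyloxydiene may instead attack the activated formyl group in an aldol sense. Facial shielding may also be incomplete. The fallback sets out from 4. It replaces strong Lewis-acid activation of the dienophile with a much more nucleophilic diene under hydrogen-bond catalysis.
- The commercial (E)-3-(tert-butyldimethylsilyloxy)-N,N-dimethylbuta-1,3-dien-1-amine should add to 4 in toluene at −78 to −40 °C. The catalyst would be the appropriate antipode of 2,2-dimethyl-α,α,α′,α′-tetra(1-naphthyl)-1,3-dioxolane-4,5-dimethanol.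
- Both donor groups direct C9 to C10 and the amino-bearing C6 to C5, and the E geometry of 4 again fixes the C5/C10 relation. This should give the endo amino silyl enol ether F1.
- Olefination as in step 4 would give the vinyl sulfone F2.
- HF in MeCN would remove the silyl group and expel dimethylamine to leave the C6=C7 enone F3.
- 1,4-Hydrosilylation with i-Pr3SiH and Pt2[(CH2=CHSiMe2)2O]3 would place hydrogen on C6 and silicon on the C8 oxygen, which comes back to the route at 6.

Step 6. Reduction of the ketyl to the primary alcohol, or pinacol dimerisation, may outrun the slow attack on the neopentyl alkene carbon. A boat-like transition state may also erode the C3/C4 control. The fallback sets out from 7 and forms the same C3–C4 bond one oxidation level higher, with an acyl radical in place of the ketyl.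
- A thiol-catalysed radical-chain hydroacylation (tert-dodecanethiol, 1,1′-azobis(cyclohexanecarbonitrile), toluene, 100 °C) abstracts the formyl hydrogen.
- The acyl radical is small and nucleophilic and can be neither over-reduced nor dimerised to a pinacol. It should close 6-exo on C4 to give the 3-ketone F4, in which C4 lies α to the carbonyl and can settle in the equatorial position.
- Li in NH3–THF–EtOH would then cleave the C–S bond and reduce the ketone to the more stable equatorial alcohol in one operation. An E1cB loss of sulfinate would only lead through the 4-methylene ketone to the same product.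
- This comes back at 12 and also replaces step 7.

Step 16. The base may remove a proton from a γ-methyl of the isopropylidene group or from the trienoate chain instead of from hindered C9. That would put oxygen on the wrong carbon or degrade the ester. The fallback sets out from 23 and introduces the oxygen without any strong base.
- Mn(OAc)3 in refluxing benzene acetoxylates enones at the α′ carbon through a manganese enolate and should give the 9-acetate F5. The C9 epimers equilibrate to the equatorial one.
- Brief methanolysis with K2CO3 in MeOH at 0 °C should cleave the activated α-keto acetate much faster than the hindered conjugated trienoate, arriving at 25.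

Further compounds
F1 | step 3 | methyl 3-[(1S,5S,6R)-5-(dimethylamino)-6-formyl-6-methyl-3-(tert-butyldimethylsilyloxy)cyclohex-3-en-1-yl]propanoate | COC(=O)CC[C@H]1CC(O[Si](C)(C)C(C)(C)C)=C[C@H](N(C)C)[C@]1(C)C=O
F2 | step 3 | methyl 3-[(1S,5S,6S)-5-(dimethylamino)-6-methyl-6-[(E)-2-(phenylsulfonyl)ethenyl]-3-(tert-butyldimethylsilyloxy)cyclohex-3-en-1-yl]propanoate | COC(=O)CC[C@H]1CC(O[Si](C)(C)C(C)(C)C)=C[C@H](N(C)C)[C@]1(C)/C=C/S(=O)(=O)c1ccccc1
F3 | step 3 | methyl 3-[(1S,2R)-2-methyl-5-oxo-2-[(E)-2-(phenylsulfonyl)ethenyl]cyclohex-3-en-1-yl]propanoate | COC(=O)CC[C@H]1CC(=O)C=C[C@]1(C)/C=C/S(=O)(=O)c1ccccc1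
F4 | step 6 | (1R,4aS,8aS)-8a-methyl-1-(phenylsulfonylmethyl)-6-(triisopropylsilyloxy)-3,4,4a,5,8,8a-hexahydronaphthalen-2(1H)-one | O=C1CC[C@H]2CC(O[Si](C(C)C)(C(C)C)C(C)C)=CC[C@]2(C)[C@H]1CS(=O)(=O)c1ccccc1
F5 | step 16 | (1R,2R,4aR,5S,8aR)-5-acetoxy-1,8a-dimethyl-6-oxo-7-(propan-2-ylidene)decahydronaphthalen-2-yl (2E,4E,6E)-5-methyldodeca-2,4,6-trienoate | CCCCC/C=C/C(C)=C/C=C/C(=O)O[C@@H]1CC[C@H]2[C@H](OC(C)=O)C(=O)C(=C(C)C)C[C@]2(C)[C@H]1C
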